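**Strategy.** Everything rests on cutting two adjacent bonds of the benzene ring at once: C5–CH3 and the bond from C6 to the first chain carbon. C6 is meta to the oxygens on C2 and C4, so electrophilic substitution cannot reach it, but a C6 iodide flanked by the C1 ester and a free C5–H is set up for a palladium/norbornene relay. In one operation this relay methylates C5 with methyl tosylate and joins C6 to 13-methyltetradec-1-yne. The precursor is benzyl 2,4-bis(benzyloxy)-6-iodobenzoate; all three oxygens carry benzyl groups, so one final hydrogenation saturates the chain and frees both phenols and the acid under neutral conditions.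

Key step: step 8

Numbering: ring atoms are numbered as in the target acid (C1 carboxyl-bearing, C2 and C4 oxygen-bearing, C3 H, C5 methyl, C6 chain).
Assumption: 5-iodobenzene-1,3-diol and 12-methyltridecanoic acid are taken as catalogue compounds; the target side chain is read as 13-methyltetradecyl (fifteen carbons).

Step 1
Reactants: 1 5-iodobenzene-1,3-diol
Product: 2 1,3-bis(benzyloxy)-5-iodobenzene
Conditions: BnBr (2.3 equiv), K2CO3, DMF, rt to 50 °C
Reagents that add atoms: benzyl bromide, BrCc1ccccc1
Why: Williamson ether synthesis: both phenoxides should be O-benzylated by the reactive benzylic bromide in DMF, and the aryl iodide is inert to carbonate.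

Step 2
Reactants: 2 1,3-bis(benzyloxy)-5-iodobenzene
Product: 4 2,4-bis(benzyloxy)-6-iodobenzaldehyde, via iminium chloride 3 (not isolated)
Conditions: POCl3 (2 equiv), DMF, 0 °C to 75 °C; then aq. NaOAc, rt
Reagents that add atoms: N,N-dimethylformamide, CN(C)C=O; water, O
Why: Vilsmeier–Haack formylation: the chloroiminium electrophile should attack next to iodine, para to one benzyloxy group and ortho to the other, a site less crowded than the one between the two ethers, and buffered aqueous work-up hydrolyses the iminium salt to the aldehyde.

Step 3
Reactants: 4 2,4-bis(benzyloxy)-6-iodobenzaldehyde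
Product: 5 2,4-bis(benzyloxy)-6-iodobenzoic acid
Conditions: NaClO2, NaH2PO4, 2-methyl-2-butene (excess), THF/t-BuOH/H2O, 0 °C to rt
Reagents that add atoms: sodium chlorite, [Na+].[O-]Cl=O
Why: Pinnick oxidation: chlorous acid converts the aldehyde into the acid without touching the aryl iodide or the benzyl ethers, and excess 2-methyl-2-butene traps hypochlorous acid before it can chlorinate the electron-rich ring.

Step 4
Reactants: 5 2,4-bis(benzyloxy)-6-iodobenzoic acid
Product: 6 benzyl 2,4-bis(benzyloxy)-6-iodobenzoate
Conditions: BnBr (1.2 equiv), K2CO3, DMF, rt
Reagents that add atoms: benzyl bromide, BrCc1ccccc1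
Why: Carboxylate alkylation (SN2 esterification): the new bond is made at oxygen, away from the carbonyl carbon shielded by two ortho substituents, so steric hindrance should not slow it.

Step 5
Reactants: 7 12-methyltridecanoic acid
Product: 8 12-methyltridecan-1-ol
Conditions: LiAlH4, THF, 0 °C to reflux; aq. NaOH work-up
Reagents that add atoms: none
Why: Hydride reduction of a carboxylic acid to the primary alcohol by LiAlH4; the saturated chain carries no other functional group.

Step 6
Reactants: 8 12-methyltridecan-1-ol
Product: 9 12-methyltridecanal
Conditions: TEMPO (10 mol %), PhI(OAc)2 (1.1 equiv), CH2Cl2, rt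
Reagents that add atoms: none
Why: TEMPO-catalysed oxoammonium oxidation with PhI(OAc)2 as terminal oxidant should stop at the aldehyde in anhydrous CH2Cl2.

Step 7
Reactants: 9 12-methyltridecanal
Product: 10 13-methyltetradec-1-yne
Conditions: dimethyl (1-diazo-2-oxopropyl)phosphonate (1.3 equiv), K2CO3, MeOH, 0 °C to rt
Reagents that add atoms: dimethyl (1-diazo-2-oxopropyl)phosphonate, COP(=O)(OC)C(=[N+]=[N-])C(C)=O
Why: Ohira–Bestmann variant of the Seyferth–Gilbert homologation: methanolysis of the reagent releases the diazomethylphosphonate anion, which adds to the aldehyde, and loss of phosphate and N2 with 1,2-hydride shift of the alkylidene carbene gives the terminal alkyne under mild base.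

Step 8
Reactants: 6 benzyl 2,4-bis(benzyloxy)-6-iodobenzoate; 10 13-methyltetradec-1-yne; 11 methyl 4-methylbenzenesulfonate
Product: 12 benzyl 2,4-bis(benzyloxy)-5-methyl-6-(13-methyltetradec-1-yn-1-yl)benzoate
Conditions: Pd(OAc)2 (10 mol %), tri(2-furyl)phosphine (22 mol %), norbornene (2 equiv), Cs2CO3 (3 equiv), 11 (2.5 equiv), MeCN, 85 °C; 10 (1.5 equiv) added by syringe pump over about 6 h
Reagents that add atoms: none
Why: Zerovalent palladium inserts into the C6–I bond of 6, norbornene carbopalladates the aryl–palladium bond, and base-assisted palladation of C5–H, the only free position ortho to C6, gives a five-membered aryl–norbornyl palladacycle of divalent palladium. Methyl tosylate 11 adds oxidatively to give tetravalent palladium, and reductive elimination forms the C5–CH3 bond. With the C1 ester and the new C5 methyl now both flanking C6, norbornene is expelled by beta-carbon elimination, and the aryl–palladium species at C6 couples with the acetylide formed from 10 and Cs2CO3 in a copper-free Sonogashira-type termination that returns zerovalent palladium. The closest known reaction type is the Catellani ortho-alkylation of ortho-substituted aryl iodides with alkyl sulfonates, ended at the ipso carbon by a terminal alkyne. No ring is formed in the product and no stereocentre is created. The step needs exactly one methylation before the ipso coupling: the C1 ester leaves only C5–H for the relay and lets norbornene leave only once C5 is filled, and slow addition of 10 keeps direct alkynylation of unmethylated aryl–palladium low.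

Step 9
Reactants: 12 benzyl 2,4-bis(benzyloxy)-5-methyl-6-(13-methyltetradec-1-yn-1-yl)benzoate
Product: 13 2,4-dihydroxy-5-methyl-6-(13-methyltetradecyl)benzoic acid
Conditions: H2 (1–3 bar), 10% Pd/C, EtOAc/MeOH, rt; filtration, evaporation below 30 °C
Reagents that add atoms: none
Why: Heterogeneous catalytic hydrogenation with hydrogenolysis: the alkyne is saturated and the three O–benzyl bonds are cleaved to toluene in the same flask, so the decarboxylation-prone 2,4-dihydroxybenzoic acid is released under neutral conditions at room temperature and no stereocentre is involved.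

**Compound list**

1 | 5-iodobenzene-1,3-diol | Oc1cc(O)cc(I)c1 | starting material
2 | 1,3-bis(benzyloxy)-5-iodobenzene | Ic1cc(OCc2ccccc2)cc(OCc2ccccc2)c1 | intermediate
3 | N-[2,4-bis(benzyloxy)-6-iodobenzylidene]-N-methylmethanaminium chloride (iminium chloride, not isolated) | C[N+](C)=Cc1c(I)cc(OCc2ccccc2)cc1OCc1ccccc1.[Cl-] | intermediate
4 | 2,4-bis(benzyloxy)-6-iodobenzaldehyde | O=Cc1c(I)cc(OCc2ccccc2)cc1OCc1ccccc1 | intermediate
5 | 2,4-bis(benzyloxy)-6-iodobenzoic acid | OC(=O)c1c(I)cc(OCc2ccccc2)cc1OCc1ccccc1 | intermediate
6 | benzyl 2,4-bis(benzyloxy)-6-iodobenzoate | O=C(OCc1ccccc1)c1c(I)cc(OCc2ccccc2)cc1OCc1ccccc1 | intermediate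
7 | 12-methyltridecanoic acid | CC(C)CCCCCCCCCCC(=O)O | starting material
8 | 12-methyltridecan-1-ol | CC(C)CCCCCCCCCCCO | intermediate
9 | 12-methyltridecanal | CC(C)CCCCCCCCCCC=O | intermediate
10 | 13-methyltetradec-1-yne | C#CCCCCCCCCCCC(C)C | intermediate
11 | methyl 4-methylbenzenesulfonate | COS(=O)(=O)c1ccc(C)cc1 | starting material
12 | benzyl 2,4-bis(benzyloxy)-5-methyl-6-(13-methyltetradec-1-yn-1-yl)benzoate | O=C(OCc1ccccc1)c1c(OCc2ccccc2)cc(OCc2ccccc2)c(C)c1C#CCCCCCCCCCCC(C)C | intermediate
13 | 2,4-dihydroxy-5-methyl-6-(13-methyltetradecyl)benzoic acid | Cc1c(O)cc(O)c(C(=O)O)c1CCCCCCCCCCCCC(C)C | target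

**Step count.** Total: 9 steps. Longest linear sequence: 6 steps (steps 1, 2, 3, 4, 8, 9); the alkyne branch (steps 5, 6, 7) joins at step 8.

**Steps most likely to fail**

First, step 8. The relay may stall at C–H palladation of C5, which is flanked by the C4 benzyloxy group. The aryl–palladium species at C6 would then be intercepted by the alkyne before methylation or end in norbornene-containing side products; oligomerisation of the alkyne may compete as well. The fallback sets out from 6 and comes back at 12, making the two bonds in separate classical operations. Electrophilic bromination of 6 with N-bromosuccinimide in MeCN at rt should take place at C5, para to the C2 benzyloxy group, and give benzyl 2,4-bis(benzyloxy)-5-bromo-6-iodobenzoate F1. Sonogashira coupling of F1 with alkyne 10 (PdCl2(PPh3)2, CuI, Et3N, THF, rt to 40 °C) should engage only the more reactive C6–I bond and give benzyl 2,4-bis(benzyloxy)-5-bromo-6-(13-methyltetradec-1-yn-1-yl)benzoate F2. Suzuki–Miyaura methylation of the C5 bromide with trimethylboroxine (Pd(OAc)2, SPhos, K2CO3, dioxane, 90 °C) should then give 12.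

Second, step 9. Reduction may stop short: the alkyne sits between two ortho substituents, three benzyl groups must leave one after another, and traces of iodide or phosphine carried over from step 8 may poison the catalyst. Long exposure also invites decarboxylation of the free acid. The fallback sets out from 12 and comes back at 13, separating saturation from deprotection. H2 over PtO2 in EtOAc at rt should saturate the alkyne with the benzyl groups left in place and give benzyl 2,4-bis(benzyloxy)-5-methyl-6-(13-methyltetradecyl)benzoate F3. Non-reductive debenzylation with BCl3 and pentamethylbenzene as cation trap in CH2Cl2 at −78 °C should then cleave both aryl benzyl ethers and the benzyl ester and give 13 after cold aqueous work-up.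

Third, step 2. Formylation may show poor site selectivity, with attack between the two benzyloxy groups instead of next to iodine, or may be slow on the crowded ring. The fallback sets out from 1 and comes back at 4, formylating before protection so that the free phenols control the site. Vilsmeier–Haack formylation of diol 1 (POCl3, DMF, MeCN, 0 °C to rt; aqueous hydrolysis) should give 2,4-dihydroxy-6-iodobenzaldehyde F4, since free resorcinols react para to one hydroxyl far more readily than between the two. Double benzylation of F4 (BnBr, K2CO3, DMF, 60 °C) should give 4, bypassing compound 2.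

**Further compounds**

F1 | step 8 | benzyl 2,4-bis(benzyloxy)-5-bromo-6-iodobenzoate | O=C(OCc1ccccc1)c1c(OCc2ccccc2)cc(OCc2ccccc2)c(Br)c1I
F2 | step 8 | benzyl 2,4-bis(benzyloxy)-5-bromo-6-(13-methyltetradec-1-yn-1-yl)benzoate | O=C(OCc1ccccc1)c1c(OCc2ccccc2)cc(OCc2ccccc2)c(Br)c1C#CCCCCCCCCCCC(C)C
F3 | step 9 | benzyl 2,4-bis(benzyloxy)-5-methyl-6-(13-methyltetradecyl)benzoate | O=C(OCc1ccccc1)c1c(OCc2ccccc2)cc(OCc2ccccc2)c(C)c1CCCCCCCCCCCCC(C)C
F4 | step 2 | 2,4-dihydroxy-6-iodobenzaldehyde | O=Cc1c(O)cc(O)cc1I
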